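**Late split.** Some 7.93 parts of the charge stand apart from each part of D at the last red reading. We call this the late split: charge that is neither D nor J, divided by D, once D has stopped moving. In the red run D nearly stops, going from 12.0% to 11.2% between 8.00 min and 20.0 min. If that stop is a balance, the rate out of D and the rate back into it match, and their quotient holds no time. The violet run, charged with 40 mM against the red 10 mM, reads 8.13. Its percentages track the red ones closely, so we take one curve for the flask's 20 mM.

| flask | J | remark | time |
|---|---|---|---|
| red | 10 mM | run made earlier |  |
| violet | 40 mM | run made earlier |  |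
| flask | 20 mM |  | 15 min |

| run | time / min | D / % | J / % |
|---|---|---|---|
| red | 0.417 | 17.1 | 56.7 |
| red | 0.833 | 26.3 | 42.0 |
| red | 2.00 | 30.2 | 19.7 |
| red | 4.00 | 20.9 | 5.6 |
| red | 8.00 | 12.0 | 0 |
| red | 20.0 | 11.2 | 0 |
| violet | 0.417 | 17.6 | 56.4 |
| violet | 0.833 | 25.6 | 43.4 |
| violet | 2.00 | 29.8 | 20.3 |
| violet | 4.00 | 20.6 | 6.8 |
| violet | 8.00 | 12.7 | 0.8 |
| violet | 20.0 | 10.9 | 0.5 |

(scatter of a reading: 0.5 percentage points)

- the earlier runs were read with a standard deviation of 0.5 percentage points

* the best time, 15 min at the latest, for D
* the amount of D, in percent of the J charged, at that time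
* earliest time at which at least nineteen twentieths of that best amount are there, in min
* latest time at which they still are, in min

**Turned round.** For the best time to be the last one allowed, 15 min, late D would have to pass the red peak reading of 30.2%, which means a split under 2.31. The red split stands 3.43 times above that. So we commit to an early best near the red peak, followed by a fall toward the late value: the kinetic side of kinetic against thermodynamic control.

**The forecast.** It holds that “the network behaves as first order” and puts the best at 1.6 min, with 31%, and the asked window from 1.1 min to 2.15 min.

**The flask.** It gives 30.1% at 1.63 min, with the window from 1.13 min to 2.28 min, and each value lies within the forecast's margin.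

    J ⇌ E (K = 0.470, k = 0.00280 s⁻¹)
    E → Z (k = 0.0200 s⁻¹)
    D ⇌ Z (K = 8.10, k = 0.0120 s⁻¹)
    J → D (k = 0.0120 s⁻¹)
    J ⇌ Q (K = 0.340, k = 0.290 s⁻¹)

**Split again.** At 15.0 min the flask holds 11.0% of D and 89.0% of Z, the product no reading showed, with 0.00714% of J left. Its late split is 8.09, above the 2.32 that its own best of 30.1% asks for. The neighbouring flask, the same charge read at 10 min, holds 11.4% of D and 88.4% of Z, with 0.15% of J left. Its highest D up to then was 30.1%, and its split at that reading is 7.76.

(The earlier runs and the new flask are calculated with constants of no real substance; the scatter is artificial.)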